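## Retrosynthetic overview

1. The target is released by saponifying two ester protecting groups and re-closing both δ-lactones. Before that, a Julia–Kocienski olefination joins the oxolane-core aldehyde to a cyclopropyl-lactone PT-sulfone (E-alkene), and a double Z-selective Wittig reaction installs both skipped dienes.
2. The oxolane is closed by cross-metathesis with but-2-enal followed by intramolecular oxa-Michael addition of a secondary hydroxyl, which sets the ring carbon carrying the octadienyl chain.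
3. The acyclic precursor comes from a Paterson anti-aldol of an α-benzoyloxy ketone with the cyclopropyl-lactone aldehyde, then an Evans–Tishchenko anti-reduction. The ketone is made from an L-malic acid Weinreb amide and a homoallylic iodide from an Evans alkylation.
4. Aldehyde and sulfone share one alcohol, built by Charette cyclopropanation, Brown allylation, acryloylation and ring-closing metathesis.
5. Ring order: cyclopropane, δ-lactone (RCM), oxolane (oxa-Michael). The second cyclopropane/lactone pair arrives ready-made in the Julia step.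

Assumption: commercial reagents that appear only on Conditions lines are not numbered, and the face selectivity of the aldol in step 25 is taken to follow the Paterson model for α-benzoyloxy ketones.

Abbreviations: TBDPS = tert-butyl(diphenyl)silyl; TBS = tert-butyl(dimethyl)silyl; TIPS = tri(propan-2-yl)silyl; Bz = benzoyl; Ac = acetyl; PT = 1-phenyl-1H-tetrazol-5-yl; CPL = (1R,2R)-2-[(2R)-6-oxooxan-2-yl]cyclopropyl. Full names are in the compound list.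

## Route

**Cyclopropyl-lactone fragment (steps 1–12)**

Step 1
Reactants: 1 but-2-yne-1,4-diol
Product: 2 (2E)-but-2-ene-1,4-diol
Conditions: LiAlH4, THF, reflux; aqueous NaOH work-up
Reagents that add atoms: none
Why: Trans-hydroalumination of the propargylic alkoxide (alkyne reduction) gives only the E-alkene.

Step 2
Reactants: 2 (2E)-but-2-ene-1,4-diol
Product: 3 (2E)-4-(TBDPS-oxy)but-2-en-1-ol
Conditions: NaH (1.0 equiv), THF, 0 °C; TBDPSCl, 0 °C → rt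
Reagents that add atoms: tert-butyl(chloro)diphenylsilane, CC(C)(C)[Si](Cl)(c1ccccc1)c1ccccc1
Why: O-silylation of the sparingly soluble mono-sodium alkoxide of the symmetric diol gives the mono-silyl ether; no stereocentre is formed.

Step 3
Reactants: 3 (2E)-4-(TBDPS-oxy)but-2-en-1-ol
Product: 4 [(1R,2R)-2-(TBDPS-oxymethyl)cyclopropyl]methanol
Conditions: Et2Zn, CH2I2, DME, CH2Cl2, −10 °C; (4S,5S)-2-butyl-N,N,N′,N′-tetramethyl-1,3,2-dioxaborolane-4,5-dicarboxamide (1.2 equiv); → rt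
Reagents that add atoms: diiodomethane, ICI
Why: Charette asymmetric Simmons–Smith cyclopropanation, in which the zinc alkoxide bound to the (S,S)-dioxaborolane directs Zn(CH2I)2 to one alkene face and the E-alkene is converted stereospecifically into the trans (1R,2R)-cyclopropane.

Step 4
Reactants: 4 [(1R,2R)-2-(TBDPS-oxymethyl)cyclopropyl]methanol
Product: 5 (1R,2R)-2-(TBDPS-oxymethyl)cyclopropane-1-carbaldehyde
Conditions: Dess–Martin periodinane, CH2Cl2, 0 °C → rt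
Reagents that add atoms: none
Why: Dess–Martin oxidation of the primary alcohol stops at the aldehyde, and the cyclopropane stereocentres are safe because a cyclopropanecarbaldehyde does not enolise readily.

Step 5
Reactants: 5 (1R,2R)-2-(TBDPS-oxymethyl)cyclopropane-1-carbaldehyde
Product: 6 (1R)-1-[(1R,2R)-2-(TBDPS-oxymethyl)cyclopropyl]but-3-en-1-ol
Conditions: (+)-Ipc2B(allyl) (from (−)-α-pinene, 1 M in pentane), Et2O, −78 °C; then NaOH, H2O2, 0 °C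
Reagents that add atoms: (+)-B-allyldiisopinocampheylborane, C=CCB([C@H]1C[C@H]2C[C@@H]([C@@H]1C)C2(C)C)[C@H]1C[C@H]2C[C@@H]([C@@H]1C)C2(C)C
Why: Brown asymmetric allylboration through a chair transition state, in which the reagent from (−)-α-pinene delivers allyl to the Re face and sets the 1R carbinol under reagent control.

Step 6
Reactants: 6 (1R)-1-[(1R,2R)-2-(TBDPS-oxymethyl)cyclopropyl]but-3-en-1-ol
Product: 7 (1R)-1-[(1R,2R)-2-(TBDPS-oxymethyl)cyclopropyl]but-3-en-1-yl prop-2-enoate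
Conditions: acryloyl chloride, Et3N, DMAP (cat.), CH2Cl2, 0 °C
Reagents that add atoms: prop-2-enoyl chloride, C=CC(Cl)=O
Why: O-acylation (esterification) of the secondary alcohol proceeds with retention because the C–O bond is not broken.

Step 7
Reactants: 7 (1R)-1-[(1R,2R)-2-(TBDPS-oxymethyl)cyclopropyl]but-3-en-1-yl prop-2-enoate
Product: 8 (6R)-6-[(1R,2R)-2-(TBDPS-oxymethyl)cyclopropyl]-5,6-dihydro-2H-pyran-2-one
Conditions: second-generation Grubbs catalyst RuCl2(=CHPh)(H2IMes)(PCy3) (5 mol%), CH2Cl2 (5 mM), reflux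
Reagents that add atoms: none
Why: Ring-closing metathesis between the acrylate and the terminal alkene closes the six-membered unsaturated lactone with loss of ethene, and the cyclopropane is inert to the carbene.

Step 8
Reactants: 8 (6R)-6-[(1R,2R)-2-(TBDPS-oxymethyl)cyclopropyl]-5,6-dihydro-2H-pyran-2-one
Product: 9 (6R)-6-[(1R,2R)-2-(TBDPS-oxymethyl)cyclopropyl]oxan-2-one
Conditions: H2 (3 atm), RhCl(PPh3)3 (5 mol%), toluene/EtOH, rt
Reagents that add atoms: none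
Why: Homogeneous hydrogenation saturates the conjugated cis-alkene without hydrogenolysis of the cyclopropane or of the cyclopropylcarbinyl C–O bond.

Step 9
Reactants: 9 (6R)-6-[(1R,2R)-2-(TBDPS-oxymethyl)cyclopropyl]oxan-2-one
Product: 10 (6R)-6-[(1R,2R)-2-(hydroxymethyl)cyclopropyl]oxan-2-one
Conditions: Bu4NF, AcOH (1:1), THF, rt
Reagents that add atoms: none
Why: Fluoride-mediated desilylation, buffered with acetic acid so that the lactone is not opened.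

Step 10
Reactants: 10 (6R)-6-[(1R,2R)-2-(hydroxymethyl)cyclopropyl]oxan-2-one
Product: 11 (1R,2R)-2-[(2R)-6-oxooxan-2-yl]cyclopropane-1-carbaldehyde
Conditions: Dess–Martin periodinane, CH2Cl2, 0 °C → rt
Reagents that add atoms: none
Why: Dess–Martin oxidation gives the non-enolisable cyclopropyl aldehyde and leaves the lactone untouched.

Step 11
Reactants: 10 (6R)-6-[(1R,2R)-2-(hydroxymethyl)cyclopropyl]oxan-2-one
Product: 12 (6R)-6-[(1R,2R)-2-(PT-sulfanylmethyl)cyclopropyl]oxan-2-one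
Conditions: 1-phenyl-1H-tetrazole-5-thiol, PPh3, DIAD, THF, 0 °C → rt
Reagents that add atoms: 1-phenyl-1H-tetrazole-5-thiol, Sc1nnnn1-c1ccccc1
Why: Mitsunobu thioetherification at the primary carbon, remote from all stereocentres.

Step 12
Reactants: 12 (6R)-6-[(1R,2R)-2-(PT-sulfanylmethyl)cyclopropyl]oxan-2-one
Product: 13 (6R)-6-[(1R,2R)-2-(PT-sulfonylmethyl)cyclopropyl]oxan-2-one
Conditions: (NH4)6Mo7O24·4H2O (10 mol%), 30% H2O2, EtOH, 0 °C → rt
Reagents that add atoms: hydrogen peroxide, OO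
Why: Molybdate-catalysed sulfide-to-sulfone oxidation is chemoselective and tolerates the lactone and the cyclopropane.

**Homoallylic iodide (steps 13–16)**

Step 13
Reactants: 14 (4R)-4-benzyl-1,3-oxazolidin-2-one
Product: 15 (4R)-4-benzyl-3-[(2E)-but-2-enoyl]-1,3-oxazolidin-2-one
Conditions: n-BuLi, THF, −78 °C; (E)-but-2-enoyl chloride, −78 → 0 °C
Reagents that add atoms: (2E)-but-2-enoyl chloride, C/C=C/C(Cl)=O
Why: N-acylation of the lithiated oxazolidinone by the acid chloride.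

Step 14
Reactants: 15 (4R)-4-benzyl-3-[(2E)-but-2-enoyl]-1,3-oxazolidin-2-one
Product: 17 (4R)-4-benzyl-3-[(2S)-2-(TIPS-oxymethyl)but-3-enoyl]-1,3-oxazolidin-2-one, via sodium dienolate 16 (not isolated)
Conditions: NaN(SiMe3)2, THF, −78 °C; (i-Pr)3SiOCH2Cl, −78 → −40 °C; AcOH quench
Reagents that add atoms: (chloromethoxy)tri(propan-2-yl)silane, ClCO[Si](C(C)C)(C(C)C)C(C)C
Why: Deconjugative Evans alkylation, in which γ-deprotonation gives the chelated Z-dienolate and the alkoxymethyl chloride attacks the α-carbon anti to the benzyl group to set the 2S centre.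

Step 15
Reactants: 17 (4R)-4-benzyl-3-[(2S)-2-(TIPS-oxymethyl)but-3-enoyl]-1,3-oxazolidin-2-one
Product: 18 (2R)-2-(TIPS-oxymethyl)but-3-en-1-ol
Conditions: LiBH4, MeOH (1 equiv), Et2O, 0 °C
Reagents that add atoms: none
Why: Reductive cleavage of the imide by hydride gives the primary alcohol without enolising the α-centre and releases the auxiliary.

Step 16
Reactants: 18 (2R)-2-(TIPS-oxymethyl)but-3-en-1-ol
Product: 19 {[(2S)-2-(iodomethyl)but-3-en-1-yl]oxy}tri(propan-2-yl)silane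
Conditions: I2, PPh3, imidazole, CH2Cl2, 0 °C
Reagents that add atoms: iodine, II
Why: Appel-type iodination of the primary alcohol; the stereocentre is not involved.

**Weinreb amide and ketone (steps 17–22)**

Step 17
Reactants: 20 (2S)-2-hydroxybutanedioic acid
Product: 21 [(4S)-2,2-dimethyl-5-oxo-1,3-dioxolan-4-yl]acetic acid
Conditions: 2,2-dimethoxypropane, p-TsOH (cat.), rt
Reagents that add atoms: 2,2-dimethoxypropane, COC(C)(C)OC
Why: Acid-catalysed acetonide formation (transacetalisation) engages only the α-hydroxy acid pair as the five-membered dioxolanone and leaves the other carboxyl free, with the stereocentre retained.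

Step 18
Reactants: 21 [(4S)-2,2-dimethyl-5-oxo-1,3-dioxolan-4-yl]acetic acid
Product: 22 (5S)-5-(2-hydroxyethyl)-2,2-dimethyl-1,3-dioxolan-4-one
Conditions: BH3·SMe2, THF, 0 °C → rt; MeOH quench
Reagents that add atoms: none
Why: Borane reduces the free carboxylic acid chemoselectively via its acyloxyborane and leaves the dioxolanone carbonyl.

Step 19
Reactants: 22 (5S)-5-(2-hydroxyethyl)-2,2-dimethyl-1,3-dioxolan-4-one
Product: 23 (5S)-5-[2-(TBS-oxy)ethyl]-2,2-dimethyl-1,3-dioxolan-4-one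
Conditions: TBSCl, imidazole, CH2Cl2, 0 °C → rt
Reagents that add atoms: tert-butyl(chloro)dimethylsilane, CC(C)(C)[Si](C)(C)Cl
Why: O-silylation of the primary alcohol before it can lactonise.

Step 20
Reactants: 23 (5S)-5-[2-(TBS-oxy)ethyl]-2,2-dimethyl-1,3-dioxolan-4-one
Product: 24 (2S)-4-(TBS-oxy)-2-hydroxy-N-methoxy-N-methylbutanamide
Conditions: MeNH(OMe)·HCl, i-PrMgCl, THF, −20 → 0 °C
Reagents that add atoms: N,O-dimethylhydroxylamine hydrochloride, CNOC.Cl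
Why: Aminolysis of the activated dioxolanone carbonyl by the magnesium amide (Weinreb amide formation) expels acetone and frees the α-hydroxyl without touching the stereocentre.

Step 21
Reactants: 19 {[(2S)-2-(iodomethyl)but-3-en-1-yl]oxy}tri(propan-2-yl)silane; 24 (2S)-4-(TBS-oxy)-2-hydroxy-N-methoxy-N-methylbutanamide
Product: 26 (3S,6S)-1-(TBS-oxy)-3-hydroxy-6-(TIPS-oxymethyl)oct-7-en-4-one, via organolithium 25 (not isolated)
Conditions: 19, t-BuLi (2.1 equiv), Et2O/pentane, −78 °C; added to 24 pre-treated with i-PrMgCl (1.0 equiv) in THF, −78 → 0 °C; aqueous NH4Cl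
Reagents that add atoms: none
Why: Iodine–lithium exchange gives the primary organolithium, which adds once to the amide (Weinreb ketone synthesis) because the chelated tetrahedral intermediate survives until work-up, while the magnesium alkoxide masks the α-hydroxyl.

Step 22
Reactants: 26 (3S,6S)-1-(TBS-oxy)-3-hydroxy-6-(TIPS-oxymethyl)oct-7-en-4-one
Product: 27 (3S,6S)-1-(TBS-oxy)-4-oxo-6-(TIPS-oxymethyl)oct-7-en-3-yl benzoate
Conditions: Bz2O, i-Pr2NEt, DMAP (cat.), CH2Cl2, 0 °C → rt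
Reagents that add atoms: benzoic anhydride, O=C(OC(=O)c1ccccc1)c1ccccc1
Why: O-benzoylation installs the benzoate needed for aldol control, under conditions that do not epimerise the α-acyloxy ketone.

**Phosphonium salt (steps 23–24)**

Step 23
Reactants: 28 (3Z)-hex-3-en-1-ol
Product: 29 (3Z)-1-iodohex-3-ene
Conditions: I2, PPh3, imidazole, CH2Cl2, 0 °C
Reagents that add atoms: iodine, II
Why: Appel-type iodination of the primary alcohol leaves the Z-alkene untouched.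

Step 24
Reactants: 29 (3Z)-1-iodohex-3-ene
Product: 30 [(3Z)-hex-3-en-1-yl]triphenylphosphonium iodide
Conditions: PPh3, MeCN, reflux
Reagents that add atoms: triphenylphosphine, c1ccc(cc1)P(c1ccccc1)c1ccccc1
Why: SN2 quaternisation of triphenylphosphine by the primary iodide.

**Assembly (steps 25–34)**

Step 25
Reactants: 27 (3S,6S)-1-(TBS-oxy)-4-oxo-6-(TIPS-oxymethyl)oct-7-en-3-yl benzoate; 11 (1R,2R)-2-[(2R)-6-oxooxan-2-yl]cyclopropane-1-carbaldehyde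
Product: 32 (3S,5R,6R)-5-[(R)-hydroxy(CPL)methyl]-4-oxo-1-(TBS-oxy)-6-(TIPS-oxymethyl)oct-7-en-3-yl benzoate, via enol borinate 31 (not isolated)
Conditions: (c-C6H11)2BCl, Me2NEt, Et2O, −78 → 0 °C; 11, −78 → −20 °C; MeOH, pH 7 buffer, H2O2, 0 °C
Reagents that add atoms: none
Why: Paterson anti-aldol, in which the E-enol borinate reacts through a chair transition state with the α′-H eclipsing the enolate and the benzoate on the aldehyde side, so the (S)-benzoyloxy centre sets C5 as R and the E geometry sets the carbinol anti (R).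

Step 26
Reactants: 32 (3S,5R,6R)-5-[(R)-hydroxy(CPL)methyl]-4-oxo-1-(TBS-oxy)-6-(TIPS-oxymethyl)oct-7-en-3-yl benzoate
Product: 33 (3S,4S,5S,6R)-5-[(R)-acetyloxy(CPL)methyl]-4-hydroxy-1-(TBS-oxy)-6-(TIPS-oxymethyl)oct-7-en-3-yl benzoate
Conditions: MeCHO (8 equiv), SmI2 (0.3 equiv, premixed with the MeCHO), THF, −10 °C
Reagents that add atoms: acetaldehyde, CC=O
Why: Evans–Tishchenko reduction, in which the trivalent samarium catalyst formed from SmI2 and acetaldehyde binds the hemiacetal of the β-hydroxyl and delivers hydride intramolecularly to the ketone, giving the 1,3-anti (4S) alcohol and leaving the directing hydroxyl as its acetate.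

Step 27
Reactants: 33 (3S,4S,5S,6R)-5-[(R)-acetyloxy(CPL)methyl]-4-hydroxy-1-(TBS-oxy)-6-(TIPS-oxymethyl)oct-7-en-3-yl benzoate
Product: 34 (3S,4S,5S,6R)-5-[(R)-acetyloxy(CPL)methyl]-1,4-dihydroxy-6-(TIPS-oxymethyl)oct-7-en-3-yl benzoate
Conditions: AcOH/THF/H2O (3:1:1), rt
Reagents that add atoms: none
Why: Acid-catalysed desilylation removes the primary TBS ether much faster than the bulkier primary TIPS ether and does not promote acyl migration.

Step 28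
Reactants: 34 (3S,4S,5S,6R)-5-[(R)-acetyloxy(CPL)methyl]-1,4-dihydroxy-6-(TIPS-oxymethyl)oct-7-en-3-yl benzoate
Product: 36 (1S)-1-[(2S,3R,4R,5R)-3-[(R)-acetyloxy(CPL)methyl]-5-(2-oxoethyl)-4-(TIPS-oxymethyl)oxolan-2-yl]-3-hydroxypropyl benzoate, via hydroxy enal 35 (not isolated)
Conditions: (E)-but-2-enal (10 equiv), second-generation Hoveyda–Grubbs catalyst RuCl2(H2IMes)(=CH-C6H4-2-O-i-Pr) (10 mol%), CH2Cl2, 40 °C; then CSA (0.2 equiv), rt
Reagents that add atoms: (2E)-but-2-enal, C/C=C/C=O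
Why: Olefin cross-metathesis installs the E-enal, whose β-carbon is then attacked 5-exo by the C4 hydroxyl in an acid-catalysed intramolecular oxa-Michael addition anti to the adjacent CH2OTIPS group, giving the all-trans oxolane that is also the thermodynamic isomer.

Step 29
Reactants: 36 (1S)-1-[(2S,3R,4R,5R)-3-[(R)-acetyloxy(CPL)methyl]-5-(2-oxoethyl)-4-(TIPS-oxymethyl)oxolan-2-yl]-3-hydroxypropyl benzoate
Product: 37 (1S)-1-[(2S,3R,4R,5R)-3-[(R)-acetyloxy(CPL)methyl]-5-(2-oxoethyl)-4-(TIPS-oxymethyl)oxolan-2-yl]-3-oxopropyl benzoate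
Conditions: Dess–Martin periodinane, pyridine, CH2Cl2, 0 °C
Reagents that add atoms: none
Why: Buffered Dess–Martin oxidation of the only free hydroxyl gives the dialdehyde without β-elimination of the benzoate or the ring oxygen.

Step 30
Reactants: 37 (1S)-1-[(2S,3R,4R,5R)-3-[(R)-acetyloxy(CPL)methyl]-5-(2-oxoethyl)-4-(TIPS-oxymethyl)oxolan-2-yl]-3-oxopropyl benzoate; 30 [(3Z)-hex-3-en-1-yl]triphenylphosphonium iodide
Product: 39 (1S,3Z,6Z)-1-[(2S,3R,4R,5R)-3-[(R)-acetyloxy(CPL)methyl]-5-[(2Z,5Z)-octa-2,5-dien-1-yl]-4-(TIPS-oxymethyl)oxolan-2-yl]nona-3,6-dien-1-yl benzoate, via phosphorus ylide 38 (not isolated)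
Conditions: 30 (3.0 equiv), NaN(SiMe3)2 (2.9 equiv), THF, −78 → 0 °C; 37, −78 → −20 °C
Reagents that add atoms: none
Why: Two-directional Wittig reaction of the unstabilised ylide under lithium-free conditions gives both new alkenes Z through the kinetically favoured cis-oxaphosphetane, and at −78 °C addition to the aldehydes outruns ester attack and β-elimination.

Step 31
Reactants: 39 (1S,3Z,6Z)-1-[(2S,3R,4R,5R)-3-[(R)-acetyloxy(CPL)methyl]-5-[(2Z,5Z)-octa-2,5-dien-1-yl]-4-(TIPS-oxymethyl)oxolan-2-yl]nona-3,6-dien-1-yl benzoate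
Product: 40 (1S,3Z,6Z)-1-[(2S,3R,4R,5R)-3-[(R)-acetyloxy(CPL)methyl]-4-(hydroxymethyl)-5-[(2Z,5Z)-octa-2,5-dien-1-yl]oxolan-2-yl]nona-3,6-dien-1-yl benzoate
Conditions: HF·pyridine, pyridine, THF, 0 °C → rt
Reagents that add atoms: none
Why: Buffered fluoride desilylation removes the TIPS ether and spares the esters, the lactone and the skipped dienes.

Step 32
Reactants: 40 (1S,3Z,6Z)-1-[(2S,3R,4R,5R)-3-[(R)-acetyloxy(CPL)methyl]-4-(hydroxymethyl)-5-[(2Z,5Z)-octa-2,5-dien-1-yl]oxolan-2-yl]nona-3,6-dien-1-yl benzoate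
Product: 41 (1S,3Z,6Z)-1-[(2S,3R,4S,5R)-3-[(R)-acetyloxy(CPL)methyl]-4-formyl-5-[(2Z,5Z)-octa-2,5-dien-1-yl]oxolan-2-yl]nona-3,6-dien-1-yl benzoate
Conditions: Dess–Martin periodinane, pyridine, CH2Cl2, 0 °C
Reagents that add atoms: none
Why: Buffered Dess–Martin oxidation gives the aldehyde without epimerising C4, whose trans,trans arrangement is in any case the stable one.

Step 33
Reactants: 41 (1S,3Z,6Z)-1-[(2S,3R,4S,5R)-3-[(R)-acetyloxy(CPL)methyl]-4-formyl-5-[(2Z,5Z)-octa-2,5-dien-1-yl]oxolan-2-yl]nona-3,6-dien-1-yl benzoate; 13 (6R)-6-[(1R,2R)-2-(PT-sulfonylmethyl)cyclopropyl]oxan-2-one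
Product: 43 (1S,3Z,6Z)-1-[(2S,3R,4S,5R)-3-[(R)-acetyloxy(CPL)methyl]-5-[(2Z,5Z)-octa-2,5-dien-1-yl]-4-{(E)-2-[(1S,2R)-2-[(2R)-6-oxooxan-2-yl]cyclopropyl]ethenyl}oxolan-2-yl]nona-3,6-dien-1-yl benzoate, via potassium sulfonyl carbanion 42 (not isolated)
Conditions: 13 (1.3 equiv), KN(SiMe3)2 (1.25 equiv), DME, −60 °C, 20 min; 41, −60 °C → rt
Reagents that add atoms: none
Why: Julia–Kocienski olefination, in which the metalated PT-sulfone adds to the aldehyde and Smiles rearrangement with loss of SO2 and the tetrazololate gives the E-alkene, the α-sulfonyl cyclopropylcarbinyl anion not ring-opening.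

Step 34
Reactants: 43 (1S,3Z,6Z)-1-[(2S,3R,4S,5R)-3-[(R)-acetyloxy(CPL)methyl]-5-[(2Z,5Z)-octa-2,5-dien-1-yl]-4-{(E)-2-[(1S,2R)-2-[(2R)-6-oxooxan-2-yl]cyclopropyl]ethenyl}oxolan-2-yl]nona-3,6-dien-1-yl benzoate
Product: 45 CNP0273074.2, via seco acid 44 (not isolated)
Conditions: LiOH, THF/MeOH/H2O, rt; 1 M HCl to pH 3 at 0 °C, extraction; PPTS (cat.), CH2Cl2, rt
Reagents that add atoms: none
Why: Saponification cleaves the benzoate and acetate and opens both lactones to the seco acid, which re-closes to the two six-membered lactones on mild acid treatment (lactonisation) without affecting any stereocentre.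

## Compound list

1 | but-2-yne-1,4-diol | OCC#CCO | starting material
2 | (2E)-but-2-ene-1,4-diol | OC/C=C/CO | intermediate
3 | (2E)-4-{[tert-butyl(diphenyl)silyl]oxy}but-2-en-1-ol | OC/C=C/CO[Si](c1ccccc1)(c1ccccc1)C(C)(C)C | intermediate
4 | [(1R,2R)-2-({[tert-butyl(diphenyl)silyl]oxy}methyl)cyclopropyl]methanol | OC[C@@H]1C[C@H]1CO[Si](c1ccccc1)(c1ccccc1)C(C)(C)C | intermediate
5 | (1R,2R)-2-({[tert-butyl(diphenyl)silyl]oxy}methyl)cyclopropane-1-carbaldehyde | O=C[C@@H]1C[C@H]1CO[Si](c1ccccc1)(c1ccccc1)C(C)(C)C | intermediate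
6 | (1R)-1-[(1R,2R)-2-({[tert-butyl(diphenyl)silyl]oxy}methyl)cyclopropyl]but-3-en-1-ol | C=CC[C@@H](O)[C@@H]1C[C@H]1CO[Si](c1ccccc1)(c1ccccc1)C(C)(C)C | intermediate
7 | (1R)-1-[(1R,2R)-2-({[tert-butyl(diphenyl)silyl]oxy}methyl)cyclopropyl]but-3-en-1-yl prop-2-enoate | C=CC[C@@H](OC(=O)C=C)[C@@H]1C[C@H]1CO[Si](c1ccccc1)(c1ccccc1)C(C)(C)C | intermediate
8 | (6R)-6-[(1R,2R)-2-({[tert-butyl(diphenyl)silyl]oxy}methyl)cyclopropyl]-5,6-dihydro-2H-pyran-2-one | O=C1C=CC[C@@H](O1)[C@@H]1C[C@H]1CO[Si](c1ccccc1)(c1ccccc1)C(C)(C)C | intermediate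
9 | (6R)-6-[(1R,2R)-2-({[tert-butyl(diphenyl)silyl]oxy}methyl)cyclopropyl]oxan-2-one | O=C1CCC[C@@H](O1)[C@@H]1C[C@H]1CO[Si](c1ccccc1)(c1ccccc1)C(C)(C)C | intermediate
10 | (6R)-6-[(1R,2R)-2-(hydroxymethyl)cyclopropyl]oxan-2-one | O=C1CCC[C@@H](O1)[C@@H]1C[C@H]1CO | intermediate
11 | (1R,2R)-2-[(2R)-6-oxooxan-2-yl]cyclopropane-1-carbaldehyde | O=C[C@@H]1C[C@H]1[C@H]1CCCC(=O)O1 | intermediate
12 | (6R)-6-[(1R,2R)-2-{[(1-phenyl-1H-tetrazol-5-yl)sulfanyl]methyl}cyclopropyl]oxan-2-one | O=C1CCC[C@@H](O1)[C@@H]1C[C@H]1CSc1nnnn1-c1ccccc1 | intermediate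
13 | (6R)-6-[(1R,2R)-2-{[(1-phenyl-1H-tetrazol-5-yl)sulfonyl]methyl}cyclopropyl]oxan-2-one | O=C1CCC[C@@H](O1)[C@@H]1C[C@H]1CS(=O)(=O)c1nnnn1-c1ccccc1 | intermediate
14 | (4R)-4-benzyl-1,3-oxazolidin-2-one | O=C1N[C@H](Cc2ccccc2)CO1 | starting material
15 | (4R)-4-benzyl-3-[(2E)-but-2-enoyl]-1,3-oxazolidin-2-one | C/C=C/C(=O)N1[C@H](Cc2ccccc2)COC1=O | intermediate
16 | sodium (1Z)-1-[(4R)-4-benzyl-2-oxo-1,3-oxazolidin-3-yl]buta-1,3-dien-1-olate | [Na+].[O-]/C(=C\C=C)N1[C@H](Cc2ccccc2)COC1=O | intermediate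
17 | (4R)-4-benzyl-3-[(2S)-2-({[tri(propan-2-yl)silyl]oxy}methyl)but-3-enoyl]-1,3-oxazolidin-2-one | C=C[C@@H](CO[Si](C(C)C)(C(C)C)C(C)C)C(=O)N1[C@H](Cc2ccccc2)COC1=O | intermediate
18 | (2R)-2-({[tri(propan-2-yl)silyl]oxy}methyl)but-3-en-1-ol | C=C[C@@H](CO[Si](C(C)C)(C(C)C)C(C)C)CO | intermediate
19 | {[(2S)-2-(iodomethyl)but-3-en-1-yl]oxy}tri(propan-2-yl)silane | C=C[C@@H](CO[Si](C(C)C)(C(C)C)C(C)C)CI | intermediate
20 | (2S)-2-hydroxybutanedioic acid (L-malic acid) | O[C@@H](CC(=O)O)C(=O)O | starting material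
21 | [(4S)-2,2-dimethyl-5-oxo-1,3-dioxolan-4-yl]acetic acid | CC1(C)O[C@@H](CC(=O)O)C(=O)O1 | intermediate
22 | (5S)-5-(2-hydroxyethyl)-2,2-dimethyl-1,3-dioxolan-4-one | CC1(C)O[C@@H](CCO)C(=O)O1 | intermediate
23 | (5S)-5-(2-{[tert-butyl(dimethyl)silyl]oxy}ethyl)-2,2-dimethyl-1,3-dioxolan-4-one | CC1(C)O[C@@H](CCO[Si](C)(C)C(C)(C)C)C(=O)O1 | intermediate
24 | (2S)-4-{[tert-butyl(dimethyl)silyl]oxy}-2-hydroxy-N-methoxy-N-methylbutanamide | CON(C)C(=O)[C@@H](O)CCO[Si](C)(C)C(C)(C)C | intermediate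
25 | [(2S)-2-({[tri(propan-2-yl)silyl]oxy}methyl)but-3-en-1-yl]lithium | [Li]C[C@@H](C=C)CO[Si](C(C)C)(C(C)C)C(C)C | intermediate
26 | (3S,6S)-1-{[tert-butyl(dimethyl)silyl]oxy}-3-hydroxy-6-({[tri(propan-2-yl)silyl]oxy}methyl)oct-7-en-4-one | C=C[C@@H](CO[Si](C(C)C)(C(C)C)C(C)C)CC(=O)[C@@H](O)CCO[Si](C)(C)C(C)(C)C | intermediate
27 | (3S,6S)-1-{[tert-butyl(dimethyl)silyl]oxy}-4-oxo-6-({[tri(propan-2-yl)silyl]oxy}methyl)oct-7-en-3-yl benzoate | C=C[C@@H](CO[Si](C(C)C)(C(C)C)C(C)C)CC(=O)[C@@H](OC(=O)c1ccccc1)CCO[Si](C)(C)C(C)(C)C | intermediate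
28 | (3Z)-hex-3-en-1-ol | CC/C=C\CCO | starting material
29 | (3Z)-1-iodohex-3-ene | CC/C=C\CCI | intermediate
30 | [(3Z)-hex-3-en-1-yl]triphenylphosphonium iodide | CC/C=C\CC[P+](c1ccccc1)(c1ccccc1)c1ccccc1.[I-] | intermediate
31 | (3S,4E,6R)-1-{[tert-butyl(dimethyl)silyl]oxy}-4-[(dicyclohexylboranyl)oxy]-6-({[tri(propan-2-yl)silyl]oxy}methyl)octa-4,7-dien-3-yl benzoate | C=C[C@@H](CO[Si](C(C)C)(C(C)C)C(C)C)/C=C(/OB(C1CCCCC1)C1CCCCC1)[C@@H](OC(=O)c1ccccc1)CCO[Si](C)(C)C(C)(C)C | intermediate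
32 | (3S,5R,6R)-1-{[tert-butyl(dimethyl)silyl]oxy}-5-{(R)-hydroxy[(1R,2R)-2-[(2R)-6-oxooxan-2-yl]cyclopropyl]methyl}-4-oxo-6-({[tri(propan-2-yl)silyl]oxy}methyl)oct-7-en-3-yl benzoate | C=C[C@@H](CO[Si](C(C)C)(C(C)C)C(C)C)[C@@H](C(=O)[C@@H](OC(=O)c1ccccc1)CCO[Si](C)(C)C(C)(C)C)[C@H](O)[C@@H]1C[C@H]1[C@H]1CCCC(=O)O1 | intermediate
33 | (3S,4S,5S,6R)-5-{(R)-(acetyloxy)[(1R,2R)-2-[(2R)-6-oxooxan-2-yl]cyclopropyl]methyl}-1-{[tert-butyl(dimethyl)silyl]oxy}-4-hydroxy-6-({[tri(propan-2-yl)silyl]oxy}methyl)oct-7-en-3-yl benzoate | C=C[C@@H](CO[Si](C(C)C)(C(C)C)C(C)C)[C@@H]([C@H](O)[C@@H](OC(=O)c1ccccc1)CCO[Si](C)(C)C(C)(C)C)[C@H](OC(C)=O)[C@@H]1C[C@H]1[C@H]1CCCC(=O)O1 | intermediate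
34 | (3S,4S,5S,6R)-5-{(R)-(acetyloxy)[(1R,2R)-2-[(2R)-6-oxooxan-2-yl]cyclopropyl]methyl}-1,4-dihydroxy-6-({[tri(propan-2-yl)silyl]oxy}methyl)oct-7-en-3-yl benzoate | C=C[C@@H](CO[Si](C(C)C)(C(C)C)C(C)C)[C@@H]([C@H](O)[C@@H](OC(=O)c1ccccc1)CCO)[C@H](OC(C)=O)[C@@H]1C[C@H]1[C@H]1CCCC(=O)O1 | intermediate
35 | (3S,4S,5S,6R,7E)-5-{(R)-(acetyloxy)[(1R,2R)-2-[(2R)-6-oxooxan-2-yl]cyclopropyl]methyl}-1,4-dihydroxy-9-oxo-6-({[tri(propan-2-yl)silyl]oxy}methyl)non-7-en-3-yl benzoate | O=C/C=C/[C@@H](CO[Si](C(C)C)(C(C)C)C(C)C)[C@@H]([C@H](O)[C@@H](OC(=O)c1ccccc1)CCO)[C@H](OC(C)=O)[C@@H]1C[C@H]1[C@H]1CCCC(=O)O1 | intermediate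
36 | (1S)-1-[(2S,3R,4R,5R)-3-{(R)-(acetyloxy)[(1R,2R)-2-[(2R)-6-oxooxan-2-yl]cyclopropyl]methyl}-5-(2-oxoethyl)-4-({[tri(propan-2-yl)silyl]oxy}methyl)oxolan-2-yl]-3-hydroxypropyl benzoate | OCC[C@H](OC(=O)c1ccccc1)[C@H]1O[C@H](CC=O)[C@@H](CO[Si](C(C)C)(C(C)C)C(C)C)[C@@H]1[C@H](OC(C)=O)[C@@H]1C[C@H]1[C@H]1CCCC(=O)O1 | intermediate
37 | (1S)-1-[(2S,3R,4R,5R)-3-{(R)-(acetyloxy)[(1R,2R)-2-[(2R)-6-oxooxan-2-yl]cyclopropyl]methyl}-5-(2-oxoethyl)-4-({[tri(propan-2-yl)silyl]oxy}methyl)oxolan-2-yl]-3-oxopropyl benzoate | O=CC[C@H](OC(=O)c1ccccc1)[C@H]1O[C@H](CC=O)[C@@H](CO[Si](C(C)C)(C(C)C)C(C)C)[C@@H]1[C@H](OC(C)=O)[C@@H]1C[C@H]1[C@H]1CCCC(=O)O1 | intermediate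
38 | [(3Z)-hex-3-en-1-ylidene]triphenyl-λ5-phosphane | CC/C=C\CC=P(c1ccccc1)(c1ccccc1)c1ccccc1 | intermediate
39 | (1S,3Z,6Z)-1-[(2S,3R,4R,5R)-3-{(R)-(acetyloxy)[(1R,2R)-2-[(2R)-6-oxooxan-2-yl]cyclopropyl]methyl}-5-[(2Z,5Z)-octa-2,5-dien-1-yl]-4-({[tri(propan-2-yl)silyl]oxy}methyl)oxolan-2-yl]nona-3,6-dien-1-yl benzoate | CC/C=C\C/C=C\C[C@H](OC(=O)c1ccccc1)[C@H]1O[C@H](C/C=C\C/C=C\CC)[C@@H](CO[Si](C(C)C)(C(C)C)C(C)C)[C@@H]1[C@H](OC(C)=O)[C@@H]1C[C@H]1[C@H]1CCCC(=O)O1 | intermediate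
40 | (1S,3Z,6Z)-1-[(2S,3R,4R,5R)-3-{(R)-(acetyloxy)[(1R,2R)-2-[(2R)-6-oxooxan-2-yl]cyclopropyl]methyl}-4-(hydroxymethyl)-5-[(2Z,5Z)-octa-2,5-dien-1-yl]oxolan-2-yl]nona-3,6-dien-1-yl benzoate | CC/C=C\C/C=C\C[C@H](OC(=O)c1ccccc1)[C@H]1O[C@H](C/C=C\C/C=C\CC)[C@@H](CO)[C@@H]1[C@H](OC(C)=O)[C@@H]1C[C@H]1[C@H]1CCCC(=O)O1 | intermediate
41 | (1S,3Z,6Z)-1-[(2S,3R,4S,5R)-3-{(R)-(acetyloxy)[(1R,2R)-2-[(2R)-6-oxooxan-2-yl]cyclopropyl]methyl}-4-formyl-5-[(2Z,5Z)-octa-2,5-dien-1-yl]oxolan-2-yl]nona-3,6-dien-1-yl benzoate | CC/C=C\C/C=C\C[C@H](OC(=O)c1ccccc1)[C@H]1O[C@H](C/C=C\C/C=C\CC)[C@@H](C=O)[C@@H]1[C@H](OC(C)=O)[C@@H]1C[C@H]1[C@H]1CCCC(=O)O1 | intermediate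
42 | potassium [(1R,2R)-2-[(2R)-6-oxooxan-2-yl]cyclopropyl][(1-phenyl-1H-tetrazol-5-yl)sulfonyl]methanide | [K+].O=C1CCC[C@@H](O1)[C@@H]1C[C@H]1[CH-]S(=O)(=O)c1nnnn1-c1ccccc1 | intermediate
43 | (1S,3Z,6Z)-1-[(2S,3R,4S,5R)-3-{(R)-(acetyloxy)[(1R,2R)-2-[(2R)-6-oxooxan-2-yl]cyclopropyl]methyl}-5-[(2Z,5Z)-octa-2,5-dien-1-yl]-4-{(E)-2-[(1S,2R)-2-[(2R)-6-oxooxan-2-yl]cyclopropyl]ethenyl}oxolan-2-yl]nona-3,6-dien-1-yl benzoate | CC/C=C\C/C=C\C[C@H](OC(=O)c1ccccc1)[C@H]1O[C@H](C/C=C\C/C=C\CC)[C@@H](/C=C/[C@@H]2C[C@H]2[C@H]2CCCC(=O)O2)[C@@H]1[C@H](OC(C)=O)[C@@H]1C[C@H]1[C@H]1CCCC(=O)O1 | intermediate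
44 | (5R)-5-hydroxy-5-[(1R,2R)-2-{(R)-hydroxy[(2S,3R,4S,5R)-4-{(E)-2-[(1S,2R)-2-[(1R)-4-carboxy-1-hydroxybutyl]cyclopropyl]ethenyl}-2-[(1S,3Z,6Z)-1-hydroxynona-3,6-dien-1-yl]-5-[(2Z,5Z)-octa-2,5-dien-1-yl]oxolan-3-yl]methyl}cyclopropyl]pentanoic acid (seco acid) | CC/C=C\C/C=C\C[C@H](O)[C@H]1O[C@H](C/C=C\C/C=C\CC)[C@@H](/C=C/[C@@H]2C[C@H]2[C@H](O)CCCC(=O)O)[C@@H]1[C@H](O)[C@@H]1C[C@H]1[C@H](O)CCCC(=O)O | intermediate
45 | CNP0273074.2: (6R)-6-[(1R,2R)-2-{(R)-hydroxy[(2S,3R,4S,5R)-2-[(1S,3Z,6Z)-1-hydroxynona-3,6-dien-1-yl]-5-[(2Z,5Z)-octa-2,5-dien-1-yl]-4-{(E)-2-[(1S,2R)-2-[(2R)-6-oxooxan-2-yl]cyclopropyl]ethenyl}oxolan-3-yl]methyl}cyclopropyl]oxan-2-one | CC/C=C\C/C=C\C[C@H](O)[C@H]1O[C@H](C/C=C\C/C=C\CC)[C@@H](/C=C/[C@@H]2C[C@H]2[C@H]2CCCC(=O)O2)[C@@H]1[C@H](O)[C@@H]1C[C@H]1[C@H]1CCCC(=O)O1 | target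

## Step count and risks

Total step count: 34.
Longest linear sequence: 20 steps (steps 1–10, then steps 25–34).

Three steps most likely to fail:

Step 25 (Paterson aldol). The enol borinate carries a branched, stereogenic substituent that may slow the addition or oppose the benzoate-controlled face selectivity.

Step 28 (cross-metathesis and oxa-Michael closure). The vinyl group sits on a crowded, oxygen-rich carbon and may not undergo cross-metathesis, and the enal is sensitive. The fallback sets out from diol 34. Ozonolysis of the vinyl group (O3, CH2Cl2, −78 °C; PPh3) gives the five-membered lactol F1. Heating F1 with (triphenylphosphoranylidene)acetaldehyde in toluene converts the open hydroxy aldehyde into hydroxy enal 35 by Wittig olefination, and CSA closes it to compound 36, where the route is rejoined.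

Step 33 (Julia–Kocienski olefination). Aldehyde 41 is α-branched and β-alkoxy, so the basic sulfonyl anion may enolise it, epimerise C4 or open the ring. The fallback reverses the polarity and sets out from alcohol 40. Mitsunobu reaction with 1-phenyl-1H-tetrazole-5-thiol (PPh3, DIAD) gives the core sulfide F2, and (NH4)6Mo7O24·4H2O with H2O2 oxidises it to the core sulfone F3. KN(SiMe3)2 is then added to a mixture of F3 and the non-enolisable aldehyde 11 in DME at −60 °C, and the route is rejoined at compound 43.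

## Further compounds

F1 | step 28 | (1S)-1-[(2S,3R,4R,5RS)-3-{(R)-(acetyloxy)[(1R,2R)-2-[(2R)-6-oxooxan-2-yl]cyclopropyl]methyl}-5-hydroxy-4-({[tri(propan-2-yl)silyl]oxy}methyl)oxolan-2-yl]-3-hydroxypropyl benzoate | OCC[C@H](OC(=O)c1ccccc1)[C@H]1OC(O)[C@@H](CO[Si](C(C)C)(C(C)C)C(C)C)[C@@H]1[C@H](OC(C)=O)[C@@H]1C[C@H]1[C@H]1CCCC(=O)O1
F2 | step 33 | (1S,3Z,6Z)-1-[(2S,3R,4S,5R)-3-{(R)-(acetyloxy)[(1R,2R)-2-[(2R)-6-oxooxan-2-yl]cyclopropyl]methyl}-5-[(2Z,5Z)-octa-2,5-dien-1-yl]-4-{[(1-phenyl-1H-tetrazol-5-yl)sulfanyl]methyl}oxolan-2-yl]nona-3,6-dien-1-yl benzoate | CC/C=C\C/C=C\C[C@H](OC(=O)c1ccccc1)[C@H]1O[C@H](C/C=C\C/C=C\CC)[C@@H](CSc2nnnn2-c2ccccc2)[C@@H]1[C@H](OC(C)=O)[C@@H]1C[C@H]1[C@H]1CCCC(=O)O1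
F3 | step 33 | (1S,3Z,6Z)-1-[(2S,3R,4S,5R)-3-{(R)-(acetyloxy)[(1R,2R)-2-[(2R)-6-oxooxan-2-yl]cyclopropyl]methyl}-5-[(2Z,5Z)-octa-2,5-dien-1-yl]-4-{[(1-phenyl-1H-tetrazol-5-yl)sulfonyl]methyl}oxolan-2-yl]nona-3,6-dien-1-yl benzoate | CC/C=C\C/C=C\C[C@H](OC(=O)c1ccccc1)[C@H]1O[C@H](C/C=C\C/C=C\CC)[C@@H](CS(=O)(=O)c2nnnn2-c2ccccc2)[C@@H]1[C@H](OC(C)=O)[C@@H]1C[C@H]1[C@H]1CCCC(=O)O1
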